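## Retrosynthetic overview

- The target is unmasked last from an aryl silyl ether and a side-chain cinnamate monoester (hydride, then fluoride); neither operation touches the skeleton.
- Key disconnection: the bond between tetralin C1 and the side-chain carbinol carbon C1'. It is made together with the C2–H bond in one asymmetric aldol–Tishchenko reaction of 6,7-dimethoxy-2-tetralone with two molecules of O-silylated (E)-4-hydroxycinnamaldehyde.
- Enabling feature: C2–OH, C1 and C1'–OH form a 1,3-diol whose central carbon C1 is benzylic to the dimethoxybenzene ring and α to C2, so the target is the reduced form of a β-hydroxy ketone. The C2 ketone enolises only towards C1, and the stereotriad (side chain cis to C2–OH on the ring, anti aldol, 1,3-anti diol) is the one an all-equatorial Tishchenko chair delivers.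
- Rings: none is formed in the route; the tetralin carbocycle and both arenes are bought in the two starting materials.

Key step: step 2

Assumption: the sense of induction of the La–Li–BINOL catalyst is not established for this ketone class; the two antipodes are equally available, and which one gives the target series is to be settled on the first run.

## Route

Step 1
Reactants: 1 (E)-3-(4-hydroxyphenyl)prop-2-enal (4-hydroxycinnamaldehyde)
Product: 2 (E)-3-[4-(triisopropylsilyloxy)phenyl]prop-2-enal
Conditions: TIPSCl, imidazole, DMF, 0 °C to rt
Reagents that add atoms: triisopropylsilyl chloride, CC(C)[Si](Cl)(C(C)C)C(C)C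
Why: Imidazole-mediated O-silylation of the phenol (silyl ether formation) should proceed cleanly, the triisopropylsilyl group being chosen because it withstands the alkoxides of step 2 and the hydride of step 3 and leaves with fluoride under non-acidic conditions.

Step 2
Reactants: 3 6,7-dimethoxy-3,4-dihydronaphthalen-2(1H)-one (6,7-dimethoxy-2-tetralone); 2 (E)-3-[4-(triisopropylsilyloxy)phenyl]prop-2-enal (two molecules are incorporated)
Product: 6 (1R,2E)-1-[(1S,2R)-2-hydroxy-6,7-dimethoxy-1,2,3,4-tetrahydronaphthalen-1-yl]-3-[4-(triisopropylsilyloxy)phenyl]prop-2-en-1-yl (2E)-3-[4-(triisopropylsilyloxy)phenyl]prop-2-enoate, via aldol adduct 4 (not isolated), via hemiacetal 5 (not isolated)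
Conditions: LaLi3(binaphthoxide)3 (10 mol %, enantiomer chosen for the configuration of 6), LiOTf (10 mol %), 2 (2.4 equiv), THF, 4 Å MS, Ar, rt, slow addition of 3
Reagents that add atoms: none
Why: Proposed new method: the lanthanum–lithium binaphthoxide deprotonates C1–H of 3 (benzylic and α to the C2 carbonyl, so enolisation is regiodefined and the ring fixes the enolate as E), the enolate adds 1,2 to 2 in a reversible aldol addition to give aldolate 4, the aldolate oxygen adds to a second molecule of 2 to give hemiacetal 5, and an irreversible intramolecular hydride shift from the hemiacetal C–H to C2 through a lanthanum-bridged six-membered chair gives 6, the second aldehyde ending as the ester so that nothing is lost. The closest known reactions are the aldol–Tishchenko reaction of ketone lithium enolates with two equivalents of an aldehyde and its La–Li–BINOL-catalysed asymmetric version with aryl ethyl ketones and aryl aldehydes; the extension proposed is to a cyclic benzylic ketone and to an enal as acceptor and hydride donor. No ring of the product is closed; the only cyclic array is the transient hydride-transfer chair, which is trans-fused to the tetralone ring. C1 and C1' are set anti because the aldolates interconvert by retro-aldol reaction and only the chair carrying C8a, C3 and the styryl group equatorial transfers hydride fast (Curtin–Hammett selection), C2 is set by delivery of hydride within that chair, anti to the C1'–O bond (1,3-anti, hence C2–OH cis to the side chain), and the absolute sense is imposed by the binaphthoxide environment of the lanthanum that holds the carbonyl and hemiacetal oxygens. The step needs 1,2- rather than 1,4-addition to the enal and hydride transfer faster than dehydration of the aldolate; the oxophilic La/Li-bound enolate, the para-silyloxy donor that deactivates the β-carbon of 2, the excess of 2 and exclusion of air (2-tetralone enolates autoxidise) are relied on for this.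

Step 3
Reactants: 6 (1R,2E)-1-[(1S,2R)-2-hydroxy-6,7-dimethoxy-1,2,3,4-tetrahydronaphthalen-1-yl]-3-[4-(triisopropylsilyloxy)phenyl]prop-2-en-1-yl (2E)-3-[4-(triisopropylsilyloxy)phenyl]prop-2-enoate
Product: 7 (1S,2R)-1-[(1R,2E)-1-hydroxy-3-[4-(triisopropylsilyloxy)phenyl]prop-2-en-1-yl]-6,7-dimethoxy-1,2,3,4-tetrahydronaphthalen-2-ol
Conditions: DIBAL-H (4 equiv), CH2Cl2, −78 °C; then MeOH, aq. Rochelle salt
Reagents that add atoms: none
Why: Ester-to-alcohol reduction with DIBAL-H should cleave the cinnamate by 1,2-hydride addition at −78 °C without base or protic acid, so the aryl silyl ether, the (E)-alkene and the three stereocentres are untouched, and any ester that migrated to the C2 oxygen during step 2 converges on the same diol.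

Step 4
Reactants: 7 (1S,2R)-1-[(1R,2E)-1-hydroxy-3-[4-(triisopropylsilyloxy)phenyl]prop-2-en-1-yl]-6,7-dimethoxy-1,2,3,4-tetrahydronaphthalen-2-ol
Product: 8 (1S,2R)-1-[(1R,2E)-1-hydroxy-3-(4-hydroxyphenyl)prop-2-en-1-yl]-6,7-dimethoxy-1,2,3,4-tetrahydronaphthalen-2-ol (CNP0142972.1)
Conditions: TBAF, AcOH (1:1), THF, 0 °C to rt; pH 7 buffer work-up, Et3N-deactivated silica
Reagents that add atoms: none
Why: Fluoride-mediated cleavage of the aryl Si–O bond (desilylation) buffered with acetic acid should free the phenol without ionising the acid- and base-sensitive 4-hydroxycinnamyl-type carbinol, and no stereocentre is involved.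

## Compound list

1 | (E)-3-(4-hydroxyphenyl)prop-2-enal (4-hydroxycinnamaldehyde) | O=C/C=C/c1ccc(O)cc1 | starting material
2 | (E)-3-[4-(triisopropylsilyloxy)phenyl]prop-2-enal | O=C/C=C/c1ccc(O[Si](C(C)C)(C(C)C)C(C)C)cc1 | intermediate
3 | 6,7-dimethoxy-3,4-dihydronaphthalen-2(1H)-one (6,7-dimethoxy-2-tetralone) | COc1cc2c(cc1OC)CC(=O)CC2 | starting material
4 | (1R)-1-[(1R,2E)-1-hydroxy-3-[4-(triisopropylsilyloxy)phenyl]prop-2-en-1-yl]-6,7-dimethoxy-3,4-dihydronaphthalen-2(1H)-one, the anti aldol adduct, formed in the flask as its metal alkoxide (the descriptor at C1 is R only because C2 is a carbonyl here; the geometry is that of the target) | COc1cc2c(cc1OC)[C@H]([C@H](O)/C=C/c1ccc(O[Si](C(C)C)(C(C)C)C(C)C)cc1)C(=O)CC2 | intermediate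
5 | hemiacetal of 4 with a second molecule of 2 at the C1' oxygen, formed in the flask as its metal alkoxide; the hemiacetal carbon equilibrates and the (R) epimer drawn is the one that fits the chair | COc1cc2c(cc1OC)[C@H]([C@H](O[C@@H](O)/C=C/c1ccc(O[Si](C(C)C)(C(C)C)C(C)C)cc1)/C=C/c1ccc(O[Si](C(C)C)(C(C)C)C(C)C)cc1)C(=O)CC2 | intermediate
6 | (1R,2E)-1-[(1S,2R)-2-hydroxy-6,7-dimethoxy-1,2,3,4-tetrahydronaphthalen-1-yl]-3-[4-(triisopropylsilyloxy)phenyl]prop-2-en-1-yl (2E)-3-[4-(triisopropylsilyloxy)phenyl]prop-2-enoate | COc1cc2c(cc1OC)[C@H]([C@H](OC(=O)/C=C/c1ccc(O[Si](C(C)C)(C(C)C)C(C)C)cc1)/C=C/c1ccc(O[Si](C(C)C)(C(C)C)C(C)C)cc1)[C@H](O)CC2 | intermediate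
7 | (1S,2R)-1-[(1R,2E)-1-hydroxy-3-[4-(triisopropylsilyloxy)phenyl]prop-2-en-1-yl]-6,7-dimethoxy-1,2,3,4-tetrahydronaphthalen-2-ol | COc1cc2c(cc1OC)[C@H]([C@H](O)/C=C/c1ccc(O[Si](C(C)C)(C(C)C)C(C)C)cc1)[C@H](O)CC2 | intermediate
8 | (1S,2R)-1-[(1R,2E)-1-hydroxy-3-(4-hydroxyphenyl)prop-2-en-1-yl]-6,7-dimethoxy-1,2,3,4-tetrahydronaphthalen-2-ol | COc1cc2c(cc1OC)[C@H]([C@H](O)/C=C/c1ccc(O)cc1)[C@H](O)CC2 | target

## Summary and risks

Total step count: 4. Longest linear sequence: 4 steps (1 → 2 → 6 → 7 → 8).

Steps most likely to fail:

**Step 2.** Several processes could defeat it: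
- poor facial or enantiofacial discrimination in the hydride transfer;
- conjugate instead of carbonyl addition to the enal;
- dehydration of the aldolate to the dienone;
- self-condensation or autoxidation of the tetralone enolate.

The fallback uses known reactions only, sets out from 3 and returns at 6. Ketone 3 would be converted with TMSOTf/Et3N into its trimethylsilyl enol ether F1 (C1=C2 enol ether). F1 would be exchanged with SiCl4 (cat. Hg(OAc)2, CH2Cl2) into the trichlorosilyl enol ether F2. Chiral phosphoramide-catalysed (Lewis-base-catalysed) aldol addition of F2 to 2 at −78 °C is a reaction type known for trichlorosilyl enolates of cyclic ketones with cinnamaldehyde-type acceptors, and proceeds through a closed chair to the anti aldol. With the catalyst antipode that gives the (R)-carbinol it should give aldol adduct 4 after bicarbonate work-up, here isolated cold and used at once. Evans–Tishchenko reduction of 4 with catalytic SmI2 and 2 as hydride donor (THF, −10 °C, through hemiacetal 5 as its samarium alkoxide) should then give the 1,3-anti monoester 6.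

**Step 3.** The Lewis-acidic aluminium species may ionise the electron-rich allylic C1'–O bond, or reduction may stall on an ester that has migrated to the more hindered C2 oxygen. The fallback sets out from 6 and returns at 7. The cinnamoyl group would be transferred to methanol by base-catalysed transesterification (K2CO3, MeOH, 0 °C) instead of being reduced. This makes no new compound on the way.

**Step 4.** The polar triol may be lost while it is separated from tetrabutylammonium salts, or the 4-hydroxycinnamyl-type carbinol may ionise once the phenol is free under fluoride (allylic transposition, cyclodehydration onto the C2 hydroxyl). The fallback sets out from 6 and returns at 8, with the order of the two unmasking operations inverted. Buffered TBAF/AcOH on 6 should give the bis-phenol ester F3, which is less polar and easily freed from ammonium salts, the phenols staying protonated under the buffer. DIBAL-H (excess, CH2Cl2/THF, −78 °C, phenols carried as aluminium phenoxides) would then cleave the ester, so that 8 is released by a Rochelle-salt work-up and never meets fluoride.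

Further compounds
F1 | step 2 | [(6,7-dimethoxy-3,4-dihydronaphthalen-2-yl)oxy]trimethylsilane | COc1cc2c(cc1OC)C=C(O[Si](C)(C)C)CC2
F2 | step 2 | trichloro[(6,7-dimethoxy-3,4-dihydronaphthalen-2-yl)oxy]silane | COc1cc2c(cc1OC)C=C(O[Si](Cl)(Cl)Cl)CC2
F0 | step 3 | none | none
F3 | step 4 | (1R,2E)-1-[(1S,2R)-2-hydroxy-6,7-dimethoxy-1,2,3,4-tetrahydronaphthalen-1-yl]-3-(4-hydroxyphenyl)prop-2-en-1-yl (2E)-3-(4-hydroxyphenyl)prop-2-enoate | COc1cc2c(cc1OC)[C@H]([C@H](OC(=O)/C=C/c1ccc(O)cc1)/C=C/c1ccc(O)cc1)[C@H](O)CC2
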